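Decide first not to reckon a curve. What you need is how L divides between E and G.

| setting | Sunday's | Wednesday's | Monday's | flask |
|---|---|---|---|---|
| J | 0.70 M | 1.1 M | 0.50 M | 0.50 M |
| E | 0.55 M | 0.55 M | 0.55 M | 0.550 M |
| G | 0.50 M | 0.50 M | 0.75 M | 0.500 M |
| remark | run made earlier | run made earlier | run made earlier |  |
| time |  |  |  | 10 h |

* time up to 10 h at which X stands highest
* the amount of X, in percent of the J charged, at that time
* the first time at which X reaches 15%, in the same percent

- the numbers in the tables scatter with a standard deviation of 1 percentage point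
- what may be going on: J -> L; X <-> Q; E + L -> X; G -> Z; G + L -> D

| run | time / h | X / % | J / % |
|---|---|---|---|
| Sunday's | 0.333 | 15.7 | 60.5 |
| Sunday's | 0.667 | 26.3 | 37.6 |
| Sunday's | 1.00 | 29.3 | 21.7 |
| Sunday's | 1.50 | 30.7 | 13.0 |
| Sunday's | 3.00 | 27.0 | 2.5 |
| Sunday's | 5.00 | 20.7 | 0 |
| Sunday's | 8.00 | 19.6 | 0.9 |
| Wednesday's | 0.333 | 17.8 | 61.7 |
| Wednesday's | 0.667 | 25.1 | 37.1 |
| Wednesday's | 1.00 | 29.5 | 22.9 |
| Wednesday's | 1.50 | 31.1 | 10.2 |
| Wednesday's | 3.00 | 26.7 | 0.6 |
| Wednesday's | 5.00 | 21.4 | 0.4 |
| Wednesday's | 8.00 | 19.8 | 0.1 |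
| Monday's | 0.333 | 10.0 | 60.2 |
| Monday's | 0.833 | 21.0 | 28.9 |
| Monday's | 1.50 | 24.3 | 10.9 |
| Monday's | 4.00 | 18.7 | 0.7 |
| Monday's | 8.00 | 15.2 | 0.8 |

(standard deviation of a reading: 1 percentage point)

Read the tables at 1.50 h. Sunday's and Wednesday's rows give X as 30.7% and 31.1%, though Wednesday's run charged more J. They lie 0.4 percentage points apart, and a reading scatters by 1 point. So, with E and G held, you treat the percent curve as the same for these J charges. The flask has Sunday's E and G but less J than either run, so you extend that treatment and put it on Sunday's curve. The highest reading there is 30.7% at 1.50 h. X reads 15.7% at 0.333 h, so it passes 15% a little earlier.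

Now set Monday's row beside Sunday's. G is 0.75 M instead of 0.50 M, and J is 0.50 M instead of 0.70 M, a difference you have just chosen to set aside. X reads 24.3%, and J reads 10.9% against 13.0%. Freeze E and G at their charges. Then the share of L reaching X is E/(E + s·G). Sunday's X over Monday's is 1.26, which gives s = 1.22, how many times faster G takes L than E does at equal concentration: the selectivity factor. This is a reading, with its scatter. In the flask the share comes to 47.3%.

The forecast gives 1.4 h, 31% and 0.3 h, on the ground that “Only the E/G ratio matters”.

The flask gives X at its highest at 1.39 h, with 30.7%, and reaches 15% at 0.295 h. At that best time 12.2% of the J is still there. Your share was frozen at the charges, but at that time E stands at 62.2% and G at 54.2% of their own charges. With those amounts, s gives a share of 50.8% for that moment.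

    J → L (k = 4.20 × 10⁻⁴ /s)
    X ⇌ Q (K = 1.60, k = 1.10 × 10⁻⁴ /s)
    E + L → X (k = 0.0140 /M/s)
    G → Z (k = 3.70 × 10⁻⁷ /s)
    G + L → D (k = 0.0180 /M/s)

Take the neighbour charged with 0.12 M of G. There s gives a share of 78.9%, and scaling the flask's best X in proportion gives 51.2%. The computed neighbour gives 51.2%.

The earlier runs and the new flask were generated by integration on assumed constants.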